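A small charge of X, 2.00% of the E charged in the delta run, stands against a J reading of 8.2% at 25.0 min, so each X has by then turned over about 4.10 times. J here is a matter of counting turnovers.

| flask | E | G | Q | X | remark | time |
|---|---|---|---|---|---|---|
| gamma | 0.050 M | 0.024 M | 10 mM | 1 mM (in portions, 3) | run made earlier; portions every 8.0 min |  |
| theta | 0.050 M | 0.039 M | 10 mM | 1 mM (in portions, 3) | run made earlier; portions every 8.0 min |  |
| delta | 0.050 M | 0.059 M | 10 mM | 1 mM (in portions, 3) | run made earlier; portions every 8.0 min |  |
| alpha | 0.050 M | 0.065 M | 6.8 mM | 1 mM (in portions, 3) | run made earlier; portions every 8.0 min |  |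
| cedar | 0.012 M | 0.0300 M | 10 mM | 1.0 mM (in portions, 3) | the portions of X follow each other after 8.0 min, the first at the start | 25 min |
| elm | 0.012 M | 0.0650 M | 10 mM | 1.0 mM (in portions, 3) | the portions of X follow each other after 8.0 min, the first at the start | 25 min |
| maple | 0.050 M | 0.0650 M | 2.5 mM | 0.50 mM (in portions, 3) | the portions of X follow each other after 8.0 min, the first at the start | 25 min |
| larch | 0.050 M | 0.0200 M | 10 mM | 0.25 mM (in portions, 3) | the portions of X follow each other after 8.0 min, the first at the start | 25 min |
| ash | 0.025 M | 0.0650 M | 10 mM | 2.0 mM (in portions, 3) | the portions of X follow each other after 2.0 min, the first at the start | 25 min |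
| birch | 0.050 M | 0.0650 M | 10 mM | 1.0 mM (in portions, 3) | the portions of X follow each other after 8.0 min, the first at the start | 25 min |

| run | time / min | J / % | E / % |
|---|---|---|---|
| gamma | 5.00 | 0 | 46.1 |
| gamma | 10.0 | 0 | 19.5 |
| gamma | 15.0 | 1.6 | 8.6 |
| gamma | 20.0 | 0 | 4.9 |
| gamma | 25.0 | 3.0 | 1.5 |
| theta | 2.00 | 1.0 | 71.9 |
| theta | 6.00 | 1.1 | 35.8 |
| theta | 12.0 | 1.5 | 12.2 |
| theta | 20.0 | 3.5 | 2.8 |
| theta | 25.0 | 6.8 | 0.6 |
| delta | 2.00 | 0.6 | 71.4 |
| delta | 4.00 | 0 | 51.2 |
| delta | 8.00 | 1.3 | 25.2 |
| delta | 12.0 | 2.0 | 14.4 |
| delta | 25.0 | 8.2 | 3.4 |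
| alpha | 5.00 | 3.5 | 55.5 |
| alpha | 10.0 | 2.0 | 31.7 |
| alpha | 15.0 | 4.1 | 17.0 |
| alpha | 20.0 | 6.4 | 10.8 |
| alpha | 25.0 | 8.4 | 3.8 |

(scatter of a reading: 1 percentage point)

1. the flasks by amount of J, in percent of the E charged, highest first, at 25 min (cedar / elm / maple / larch / ash / birch)
2. the same order at 1.5 h (cedar / elm / maple / larch / ash / birch)
3. the amount of J, in percent of the E charged of the flask you put first, at 25 min
4. the amount of J, in percent of the E charged of the flask you put last, at 25 min

- what was read earlier has a scatter of 1 percentage point, one standard deviation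
- reactions considered so far: G + Z <-> X + J; X + L <-> Z; E + G -> D; E + Q -> Q + L
- no earlier run changes the charge of X; that part of a forecast is a guess

In delta, E is down to 3.4% at that reading, so by the reactions considered a pool of L stands ready to take up X as Z. Alpha with 6.8 mM of Q and 0.065 M of G reads 8.4%, and delta with 10 mM of Q and 0.059 M of G reads 8.2%, the same within the scatter of 1 percentage point. J does follow G, from 3.0% at 0.024 M in gamma to 8.2% at 0.059 M in delta. This suggests that X waits as Z, its resting state, until G + Z releases it.

The reckoning that follows is my own. The 3 portions enter after nothing, one and two intervals, so the mean X works for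

mean working time = 17.0 min.

Pooling the last J readings of the four runs against their G gives the turnover constant, 4.15 /M/min, the turnovers of one X per minute per molar of G. Its reciprocal over G is the turnover time, and a flask's count is its mean working time in turnover times. For ash:

turnover time = 3.71 min
mean working time = 23.0 min.
count of turnovers n = 6.21
X as a share of the E charged, x = 8.00%
J share a = n·x = 49.7%

The link to reforge here is G held at its charge: in G + Z ⇌ X + J each J draws one G. With G falling evenly, its mean drop is 0.5 of what J has drawn. Taking s as 0.5 of the E charged over the G charged, the J share becomes a over one plus a·s: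

ash: s = 0.192, J = 45.3%
elm: J = 36.9%
larch: s = 1.25, J = 0.700%

So in this reckoning ash stands above elm, and larch stands below both. At 1.5 h the count for ash and for elm each passes the whole E charge, so turnovers cannot rank those two there.

The forecast gives ash > elm > cedar > birch > maple > larch at 25 min and ash > elm > cedar > birch > maple > larch at 1.5 h, with 35% first and 0.7% last, noting “The ash dosing effect is a guess”, and its top lies below the 45.3% reckoned here.

The flask gives ash > elm > cedar > birch > maple > larch at 25 min, with ash at 41.9% and larch at 0.681%, and elm > ash > cedar > birch > maple > larch at 1.5 h, with elm at 90.2% and ash at 88.8%.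

    G + Z ⇌ X + J (K = 0.0650, k = 0.0690 /M/s)
    X + L ⇌ Z (K = 12000 /M, k = 16.0 /M/s)
    E + G → D (k = 5.60 × 10⁻⁴ /M/s)
    E + Q → Q + L (k = 0.270 /M/s)

In ash, 41.9% over x means 5.24 turnovers, against the 6.21 counted with G at its charge. The time given is the main reason ash stands short of its E charge: at 250 min the same flask gives 88.9% against 41.9%, which closes 81% of what is missing. On a neighbour, the larch flask with 0.0010 M of X, the same count gives 2.73%. That flask gives 2.65%.

The earlier runs and the new flask were generated by integration for substances that don't exist, and the scatter is random.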